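**Plan**

- Locants: in the benzoic acid ring C1 carries CO2H, C2 and C4 carry OH, and C6 carries the tridecyl chain C1′–C13′. Oxygen on every second ring carbon with the carboxyl on C1 is the mark of a tetraketide whose carboxyl α-carbon (C1) has condensed with the C6 carbonyl, so the benzene ring can be made from an open chain.
- Retrosynthesis: acetates, acid and phenols go back to a benzyl/silyl-protected resorcylate and on to a benzodioxinone. The ring bond C1–C6 is cut (aldol) to a diketo-dioxinone, then C5–C6 (Claisen acylation) to a keto-dioxinone and a C14 Weinreb amide, then C3–C4 (acetylation of the commercial dioxinone). In the chain, C1′–C2′ (diazoacetate homologation) and C10′–C11′ (epoxide opening) are cut.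
- Forward: the C14 acyl chain is built (steps 1–7), the dioxinone is homologated (step 8), the two are joined (step 9), the benzene ring, the only ring made, arises in step 10, and protecting-group exchange finishes the synthesis (steps 11–16).
- Stereochemistry: C12′ comes from (R)-propylene oxide. C2′ is set by (R)-BINAP–ruthenium hydrogenation of a β-keto ester. Neither centre is touched afterwards.

Key step: step 10

**Route**

Step 1
Reactants: 1 10-bromodec-1-ene; 2 (R)-propylene oxide
Product: 4 (2R)-tridec-12-en-2-ol, via dec-9-enylmagnesium bromide 3 (not isolated)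
Conditions: Mg, THF, rt to 40 °C; then CuI (cat.), 2, THF, −30 to 0 °C; aq. NH4Cl
Reagents that add atoms: none
Why: Copper-catalysed Grignard opening of a terminal epoxide is an SN2 attack at the unsubstituted carbon, so the C–O stereocentre of 2 is carried over unchanged as the (R)-carbinol.

Step 2
Reactants: 4 (2R)-tridec-12-en-2-ol
Product: 5 tert-butyldimethyl{[(2R)-tridec-12-en-2-yl]oxy}silane
Conditions: TBSCl, imidazole, DMF, rt
Reagents that add atoms: tert-butyldimethylsilyl chloride, CC(C)(C)[Si](C)(C)Cl
Why: Imidazole-promoted silylation of a secondary alcohol is a standard protection that masks the hydroxyl for the oxidative and basic steps ahead.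

Step 3
Reactants: 5 tert-butyldimethyl{[(2R)-tridec-12-en-2-yl]oxy}silane
Product: 7 (11R)-11-(tert-butyldimethylsilyloxy)dodecanal, via secondary ozonide 6 (not isolated)
Conditions: O3, CH2Cl2, −78 °C; then PPh3, −78 °C to rt
Reagents that add atoms: ozone, [O-][O+]=O
Why: Ozonolysis of the terminal alkene with reductive work-up of the ozonide gives the aldehyde one carbon shorter, and the silyl ether is inert to ozone.

Step 4
Reactants: 7 (11R)-11-(tert-butyldimethylsilyloxy)dodecanal
Product: 8 ethyl (13R)-13-(tert-butyldimethylsilyloxy)-3-oxotetradecanoate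
Conditions: N2CHCO2Et, SnCl2 (10 mol%), CH2Cl2, rt
Reagents that add atoms: ethyl diazoacetate, CCOC(=O)C=[N+]=[N-]
Why: Roskamp homologation, in which SnCl2 activates the aldehyde for attack by the diazo carbon and a 1,2-hydride shift with loss of N2 gives the β-keto ester directly.

Step 5
Reactants: 8 ethyl (13R)-13-(tert-butyldimethylsilyloxy)-3-oxotetradecanoate
Product: 9 ethyl (3R,13R)-13-(tert-butyldimethylsilyloxy)-3-hydroxytetradecanoate
Conditions: H2 (4–10 atm), RuCl2[(R)-BINAP] (cat.), EtOH, 40–50 °C
Reagents that add atoms: none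
Why: Noyori asymmetric hydrogenation, in which the ester carbonyl chelates the ketone to the (R)-BINAP–ruthenium hydride so that hydrogen reaches one face only; for 3-oxoalkanoates this gives the (3R)-alcohol under catalyst control, independent of the remote C13 centre.

Step 6
Reactants: 9 ethyl (3R,13R)-13-(tert-butyldimethylsilyloxy)-3-hydroxytetradecanoate
Product: 10 ethyl (3R,13R)-3,13-bis(tert-butyldimethylsilyloxy)tetradecanoate
Conditions: TBSOTf, 2,6-lutidine, CH2Cl2, −78 to 0 °C
Reagents that add atoms: tert-butyldimethylsilyl trifluoromethanesulfonate, CC(C)(C)[Si](C)(C)OS(=O)(=O)C(F)(F)F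
Why: Silylation with a silyl triflate and a hindered pyridine base is fast in the cold, avoids elimination of the β-hydroxy ester, and would also re-silylate any C13 hydroxyl uncovered during the hydrogenation.

Step 7
Reactants: 10 ethyl (3R,13R)-3,13-bis(tert-butyldimethylsilyloxy)tetradecanoate
Product: 11 (3R,13R)-3,13-bis(tert-butyldimethylsilyloxy)-N-methoxy-N-methyltetradecanamide
Conditions: MeNHOMe·HCl, i-PrMgCl, THF, −20 to 0 °C; aq. NH4Cl
Reagents that add atoms: N,O-dimethylhydroxylamine hydrochloride, CNOC.Cl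
Why: Weinreb amide synthesis by aminolysis of the ester with the chloromagnesium amide, run cold so that α-deprotonation and loss of the β-silyloxy group should not compete.

Step 8
Reactants: 12 2,2,6-trimethyl-4H-1,3-dioxin-4-one
Product: 14 2,2-dimethyl-6-(2-oxopropyl)-4H-1,3-dioxin-4-one, via lithium dienolate 13 (not isolated)
Conditions: LiN(SiMe3)2 (2 equiv), THF, −78 °C; then AcCl (1 equiv), −78 °C; aq. NH4Cl
Reagents that add atoms: acetyl chloride, CC(Cl)=O
Why: Vinylogous Claisen-type C-acylation, in which the lithium dienolate of the dioxinone reacts with the acid chloride at its γ-carbon (the former methyl group) and the excess dienolate takes up the proton of the more acidic product.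

Step 9
Reactants: 14 2,2-dimethyl-6-(2-oxopropyl)-4H-1,3-dioxin-4-one; 11 (3R,13R)-3,13-bis(tert-butyldimethylsilyloxy)-N-methoxy-N-methyltetradecanamide
Product: 16 6-[(6R,16R)-6,16-bis(tert-butyldimethylsilyloxy)-2,4-dioxoheptadecyl]-2,2-dimethyl-4H-1,3-dioxin-4-one, via dilithium dianion 15 (not isolated)
Conditions: LiN(iPr)2 (2 equiv per 14; 14 in excess over 11), THF, −78 °C; then 11, −78 to −40 °C; aq. NH4Cl
Reagents that add atoms: none
Why: Claisen-type acylation of a β-dicarbonyl dianion, in which the second deprotonation creates the more basic terminal carbanion that alone attacks the Weinreb amide, and the chelated tetrahedral adduct persists until the quench so that the acidic diketone does not consume dianion.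

Step 10
Reactants: 16 6-[(6R,16R)-6,16-bis(tert-butyldimethylsilyloxy)-2,4-dioxoheptadecyl]-2,2-dimethyl-4H-1,3-dioxin-4-one
Product: 18 5-[(2R,12R)-2,12-bis(tert-butyldimethylsilyloxy)tridecyl]-7-hydroxy-2,2-dimethyl-4H-1,3-benzodioxin-4-one, via cyclic aldol carbinol 17 (not isolated)
Conditions: Et3N, CH2Cl2, 0 °C to rt; then silica gel, rt
Reagents that add atoms: none
Why: Triethylamine removes a proton from the doubly activated methylene of 16 (chain C1, between dioxinone C6 and the C2 ketone), and the extended enolate reacts through its α-carbon, dioxinone C5, with the C4 ketone in an intramolecular aldol addition that forms the arene C1–C6 bond and gives carbinol 17; E1cB loss of water within the new ring and enolisation of the remaining ketone then give the phenol of 18. The closest known reaction type is the base-mediated aldol cyclisation–aromatisation of diketo-dioxinones to acetonide-masked 6-alkylresorcylates, the laboratory counterpart of polyketide folding. The one ring is closed in a 6-(enolexo)-exo-trig mode. No stereocentre is created, since the carbinol carbon of 17 becomes aromatic, and the two silyloxy-bearing carbons are not α to any carbonyl, so enolisation cannot epimerise them. The step needs C-aldol closure in preference to O-cyclisation to a pyranone or Claisen attack on the carboxyl carbon; the dioxinone secures this because it holds the carboxyl as an acylal lying trans to the chain across the ring C5=C6 bond and thus out of reach, leaving its α-carbon as the only nucleophile within six-membered distance of a ketone. The weak amine base at room temperature is also expected to spare the β-silyloxy ketone from elimination.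

Step 11
Reactants: 18 5-[(2R,12R)-2,12-bis(tert-butyldimethylsilyloxy)tridecyl]-7-hydroxy-2,2-dimethyl-4H-1,3-benzodioxin-4-one
Product: 19 7-(benzyloxy)-5-[(2R,12R)-2,12-bis(tert-butyldimethylsilyloxy)tridecyl]-2,2-dimethyl-4H-1,3-benzodioxin-4-one
Conditions: BnBr, K2CO3, acetone, 50 °C
Reagents that add atoms: benzyl bromide, BrCc1ccccc1
Why: Williamson ether synthesis on the only acidic hydroxyl, which also keeps a para-phenoxide from deactivating the dioxinone carbonyl in the next step.

Step 12
Reactants: 19 7-(benzyloxy)-5-[(2R,12R)-2,12-bis(tert-butyldimethylsilyloxy)tridecyl]-2,2-dimethyl-4H-1,3-benzodioxin-4-one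
Product: 20 benzyl 4-(benzyloxy)-2-[(2R,12R)-2,12-bis(tert-butyldimethylsilyloxy)tridecyl]-6-hydroxybenzoate
Conditions: BnOH, NaH, THF, 0 °C to rt; aq. NH4Cl
Reagents that add atoms: benzyl alcohol, OCc1ccccc1
Why: Acyl substitution (transesterification of a salicylate acetonide), in which benzyl alkoxide adds to the acylal carbonyl and the hemiketal phenoxide leaves and sheds acetone; silyl ethers and the benzyl ether tolerate the alkoxide.

Step 13
Reactants: 20 benzyl 4-(benzyloxy)-2-[(2R,12R)-2,12-bis(tert-butyldimethylsilyloxy)tridecyl]-6-hydroxybenzoate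
Product: 21 benzyl 2,4-bis(benzyloxy)-6-[(2R,12R)-2,12-bis(tert-butyldimethylsilyloxy)tridecyl]benzoate
Conditions: BnBr, Cs2CO3, DMF, rt
Reagents that add atoms: benzyl bromide, BrCc1ccccc1
Why: Williamson ether synthesis, in which the caesium phenoxide in DMF overcomes the hydrogen bond of the ortho-hydroxy ester.

Step 14
Reactants: 21 benzyl 2,4-bis(benzyloxy)-6-[(2R,12R)-2,12-bis(tert-butyldimethylsilyloxy)tridecyl]benzoate
Product: 22 benzyl 2,4-bis(benzyloxy)-6-[(2R,12R)-2,12-dihydroxytridecyl]benzoate
Conditions: HF·pyridine, pyridine, THF, 0 °C to rt; aq. NaHCO3 work-up; crude diol used at once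
Reagents that add atoms: none
Why: Fluoride-mediated cleavage of silyl ethers under buffered, non-basic conditions, chosen because a C2′ alkoxide would lactonise onto the neighbouring ester whereas the neutral alcohol beside a di-ortho-substituted benzoate should be slow to do so; benzyl ethers and ester are inert.

Step 15
Reactants: 22 benzyl 2,4-bis(benzyloxy)-6-[(2R,12R)-2,12-dihydroxytridecyl]benzoate
Product: 23 benzyl 2-[(2R,12R)-2,12-bis(acetyloxy)tridecyl]-4,6-bis(benzyloxy)benzoate
Conditions: Ac2O, pyridine, DMAP (cat.), CH2Cl2, 0 °C to rt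
Reagents that add atoms: acetic anhydride, CC(=O)OC(C)=O
Why: DMAP-catalysed acetylation (nucleophilic catalysis) of the two secondary alcohols, the only free nucleophiles present, run on the crude diol to outpace lactonisation.

Step 16
Reactants: 23 benzyl 2-[(2R,12R)-2,12-bis(acetyloxy)tridecyl]-4,6-bis(benzyloxy)benzoate
Product: 24 2-[(2R,12R)-2,12-bis(acetyloxy)tridecyl]-4,6-dihydroxybenzoic acid
Conditions: H2 (1 atm), 10% Pd/C, EtOAc, rt
Reagents that add atoms: none
Why: Hydrogenolysis of the three benzyl–oxygen bonds over palladium on carbon frees the acid and both phenols under neutral conditions that leave the alkyl acetates and both stereocentres untouched.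

**Compound list**

1 | 10-bromodec-1-ene | C=CCCCCCCCCBr | starting material
2 | (R)-propylene oxide [(2R)-2-methyloxirane] | C[C@@H]1CO1 | starting material
3 | dec-9-enylmagnesium bromide | C=CCCCCCCCC[Mg]Br | intermediate
4 | (2R)-tridec-12-en-2-ol | C[C@@H](O)CCCCCCCCCC=C | intermediate
5 | tert-butyldimethyl{[(2R)-tridec-12-en-2-yl]oxy}silane | C[C@@H](O[Si](C)(C)C(C)(C)C)CCCCCCCCCC=C | intermediate
6 | tert-butyldimethyl{[(2R)-11-(1,2,4-trioxolan-3-yl)undecan-2-yl]oxy}silane (secondary ozonide, both epimers at the ring carbon) | C[C@@H](O[Si](C)(C)C(C)(C)C)CCCCCCCCCC1OCOO1 | intermediate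
7 | (11R)-11-(tert-butyldimethylsilyloxy)dodecanal | C[C@@H](O[Si](C)(C)C(C)(C)C)CCCCCCCCCC=O | intermediate
8 | ethyl (13R)-13-(tert-butyldimethylsilyloxy)-3-oxotetradecanoate | C[C@@H](O[Si](C)(C)C(C)(C)C)CCCCCCCCCC(=O)CC(=O)OCC | intermediate
9 | ethyl (3R,13R)-13-(tert-butyldimethylsilyloxy)-3-hydroxytetradecanoate | C[C@@H](O[Si](C)(C)C(C)(C)C)CCCCCCCCC[C@@H](O)CC(=O)OCC | intermediate
10 | ethyl (3R,13R)-3,13-bis(tert-butyldimethylsilyloxy)tetradecanoate | C[C@@H](O[Si](C)(C)C(C)(C)C)CCCCCCCCC[C@@H](O[Si](C)(C)C(C)(C)C)CC(=O)OCC | intermediate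
11 | (3R,13R)-3,13-bis(tert-butyldimethylsilyloxy)-N-methoxy-N-methyltetradecanamide | C[C@@H](O[Si](C)(C)C(C)(C)C)CCCCCCCCC[C@@H](O[Si](C)(C)C(C)(C)C)CC(=O)N(C)OC | intermediate
12 | 2,2,6-trimethyl-4H-1,3-dioxin-4-one | CC1=CC(=O)OC(C)(C)O1 | starting material
13 | lithium 2,2-dimethyl-6-methylidene-6H-1,3-dioxin-4-olate | C=C1C=C(O[Li])OC(C)(C)O1 | intermediate
14 | 2,2-dimethyl-6-(2-oxopropyl)-4H-1,3-dioxin-4-one | CC(=O)CC1=CC(=O)OC(C)(C)O1 | intermediate
15 | dilithium dianion of 14 (enolates at the ring carbonyl and the side-chain ketone, terminal carbon nucleophilic) | C=C(O[Li])C=C1C=C(O[Li])OC(C)(C)O1 | intermediate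
16 | 6-[(6R,16R)-6,16-bis(tert-butyldimethylsilyloxy)-2,4-dioxoheptadecyl]-2,2-dimethyl-4H-1,3-dioxin-4-one | C[C@@H](O[Si](C)(C)C(C)(C)C)CCCCCCCCC[C@@H](O[Si](C)(C)C(C)(C)C)CC(=O)CC(=O)CC1=CC(=O)OC(C)(C)O1 | intermediate
17 | 5-[(2R,12R)-2,12-bis(tert-butyldimethylsilyloxy)tridecyl]-5-hydroxy-2,2-dimethyl-5,6-dihydro-4H-1,3-benzodioxine-4,7(8H)-dione (both C5 epimers) | C[C@@H](O[Si](C)(C)C(C)(C)C)CCCCCCCCC[C@@H](O[Si](C)(C)C(C)(C)C)CC1(O)CC(=O)CC2=C1C(=O)OC(C)(C)O2 | intermediate
18 | 5-[(2R,12R)-2,12-bis(tert-butyldimethylsilyloxy)tridecyl]-7-hydroxy-2,2-dimethyl-4H-1,3-benzodioxin-4-one | C[C@@H](O[Si](C)(C)C(C)(C)C)CCCCCCCCC[C@@H](O[Si](C)(C)C(C)(C)C)Cc1cc(O)cc2OC(C)(C)OC(=O)c12 | intermediate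
19 | 7-(benzyloxy)-5-[(2R,12R)-2,12-bis(tert-butyldimethylsilyloxy)tridecyl]-2,2-dimethyl-4H-1,3-benzodioxin-4-one | C[C@@H](O[Si](C)(C)C(C)(C)C)CCCCCCCCC[C@@H](O[Si](C)(C)C(C)(C)C)Cc1cc(OCc3ccccc3)cc2OC(C)(C)OC(=O)c12 | intermediate
20 | benzyl 4-(benzyloxy)-2-[(2R,12R)-2,12-bis(tert-butyldimethylsilyloxy)tridecyl]-6-hydroxybenzoate | C[C@@H](O[Si](C)(C)C(C)(C)C)CCCCCCCCC[C@@H](O[Si](C)(C)C(C)(C)C)Cc1cc(OCc2ccccc2)cc(O)c1C(=O)OCc1ccccc1 | intermediate
21 | benzyl 2,4-bis(benzyloxy)-6-[(2R,12R)-2,12-bis(tert-butyldimethylsilyloxy)tridecyl]benzoate | C[C@@H](O[Si](C)(C)C(C)(C)C)CCCCCCCCC[C@@H](O[Si](C)(C)C(C)(C)C)Cc1cc(OCc2ccccc2)cc(OCc2ccccc2)c1C(=O)OCc1ccccc1 | intermediate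
22 | benzyl 2,4-bis(benzyloxy)-6-[(2R,12R)-2,12-dihydroxytridecyl]benzoate | C[C@@H](O)CCCCCCCCC[C@@H](O)Cc1cc(OCc2ccccc2)cc(OCc2ccccc2)c1C(=O)OCc1ccccc1 | intermediate
23 | benzyl 2-[(2R,12R)-2,12-bis(acetyloxy)tridecyl]-4,6-bis(benzyloxy)benzoate | C[C@@H](OC(C)=O)CCCCCCCCC[C@@H](OC(C)=O)Cc1cc(OCc2ccccc2)cc(OCc2ccccc2)c1C(=O)OCc1ccccc1 | intermediate
24 | 2-[(2R,12R)-2,12-bis(acetyloxy)tridecyl]-4,6-dihydroxybenzoic acid | C[C@@H](OC(C)=O)CCCCCCCCC[C@@H](OC(C)=O)Cc1cc(O)cc(O)c1C(=O)O | target

**Step count**

Total steps: 16. Longest linear sequence: 15 (steps 1–7 and 9–16, from 10-bromodec-1-ene); step 8 is a one-step branch.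

**Steps most likely to fail**

Step 9. The dianion may act as a base toward the amide (proton transfer, then loss of silanolate by β-elimination) instead of as a nucleophile, so that acylation stalls. The fallback sets out from 11 and comes back at 16, making the bond at the aldehyde oxidation level. Amide 11 is reduced with i-Bu2AlH (THF, −78 °C) to (3R,13R)-3,13-bis(tert-butyldimethylsilyloxy)tetradecanal F1. Dianion 15, generated from 14 as in step 9, is added to F1 at −78 °C in an aldol addition, which is much faster than acylation. This should give 6-[(6R,16R)-6,16-bis(tert-butyldimethylsilyloxy)-4-hydroxy-2-oxoheptadecyl]-2,2-dimethyl-4H-1,3-dioxin-4-one F2 as a mixture of C4 epimers. Dess–Martin oxidation of F2 (CH2Cl2, NaHCO3) returns to 16.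

Step 10. Ring closure may be slow, dehydration of the carbinol incomplete, or the silyloxy group β to the C4 ketone may be eliminated before the ring forms. The fallback sets out from 16 and comes back at 21, unmasking the carboxyl first. Heating 16 with benzyl alcohol in toluene at 110 °C expels acetone in a retro-hetero-Diels–Alder reaction, and the acylketene is trapped as benzyl (9R,19R)-9,19-bis(tert-butyldimethylsilyloxy)-3,5,7-trioxoicosanoate F3. K2CO3 in i-PrOH–CH2Cl2 followed by AcOH should effect the same C1–C6 aldol and aromatisation on this more acidic open-chain triketo ester, giving benzyl 2-[(2R,12R)-2,12-bis(tert-butyldimethylsilyloxy)tridecyl]-4,6-dihydroxybenzoate F4. Double benzylation of F4 (BnBr, Cs2CO3, DMF) joins the route at 21, so steps 11–13 are skipped.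

Step 14. The C2′ hydroxyl, once free, may attack the neighbouring benzyl ester and close a six-membered lactone during desilylation or work-up. The fallback sets out from 21 and comes back at 23, avoiding the free diol. Treatment of 21 with Ac2O and catalytic Cu(OTf)2 in CH2Cl2 at rt exchanges silyl ethers directly for acetates, the silyl group leaving as its acetate, and should give 23 without passing through 22. No new compound arises.

**Further compounds**

F1 | step 9 | (3R,13R)-3,13-bis(tert-butyldimethylsilyloxy)tetradecanal | C[C@@H](O[Si](C)(C)C(C)(C)C)CCCCCCCCC[C@@H](O[Si](C)(C)C(C)(C)C)CC=O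
F2 | step 9 | 6-[(6R,16R)-6,16-bis(tert-butyldimethylsilyloxy)-4-hydroxy-2-oxoheptadecyl]-2,2-dimethyl-4H-1,3-dioxin-4-one (C4 epimers) | C[C@@H](O[Si](C)(C)C(C)(C)C)CCCCCCCCC[C@@H](O[Si](C)(C)C(C)(C)C)CC(O)CC(=O)CC1=CC(=O)OC(C)(C)O1
F3 | step 10 | benzyl (9R,19R)-9,19-bis(tert-butyldimethylsilyloxy)-3,5,7-trioxoicosanoate | C[C@@H](O[Si](C)(C)C(C)(C)C)CCCCCCCCC[C@@H](O[Si](C)(C)C(C)(C)C)CC(=O)CC(=O)CC(=O)CC(=O)OCc1ccccc1
F4 | step 10 | benzyl 2-[(2R,12R)-2,12-bis(tert-butyldimethylsilyloxy)tridecyl]-4,6-dihydroxybenzoate | C[C@@H](O[Si](C)(C)C(C)(C)C)CCCCCCCCC[C@@H](O[Si](C)(C)C(C)(C)C)Cc1cc(O)cc(O)c1C(=O)OCc1ccccc1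
F0 | step 14 | none | none
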